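A one-step world turns G into E and ends each flask at 100 percent of the charge. Maple ends at 45 % and larch at 19 %, so G has a second way out, and the yield is lower at the higher charge.

| setting | maple | larch | east | north | north-west | south-east |
|---|---|---|---|---|---|---|
| G | 0.050 M | 0.17 M | 0.059 M | 0.080 M | 0.12 M | 0.040 M |
| remark | run made earlier | run made earlier |  |  |  |  |
| time |  |  | 10 min | 10 min | 10 min | 10 min |

| run | time / min | E / % | G / % |
|---|---|---|---|
| maple | 0.500 | 11 | 58 |
| maple | 1.50 | 24 | 27 |
| maple | 3.00 | 33 | 11 |
| maple | 4.00 | 39 | 4 |
| maple | 6.00 | 44 | 5 |
| maple | 8.00 | 43 | 2 |
| maple | 10.0 | 45 | 0 |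
| larch | 1.33 | 9 | 16 |
| larch | 3.00 | 14 | 5 |
| larch | 4.00 | 16 | 6 |
| larch | 6.00 | 19 | 1 |
| larch | 8.00 | 19 | 0 |
| larch | 10.0 | 19 | 0 |

(readings scatter by 1.5 percentage points)

1. ranking by amount of E, in percent of the G charged, from high to low, at 10 min (east / north / north-west / south-east)
2. the same order at 1.0 min (east / north / north-west / south-east)
3. the amount of E, in percent of the G charged of the flask you put first, at 10 min
4. the amount of E, in percent of the G charged of the flask you put last, at 10 min

- a reading or a percentage of E counts all its forms, free or not

I assume that the share of reacting G that becomes E, the selectivity, depends on [G] and on nothing else. A richer flask then passes through each [G] of a leaner one and adds E above it. Larch's harvest, the final [E] as yield times charge with its forms counted, is 32.3 mM, and maple's is 22.5 mM. So harvest rises with charge, and I read the falling yield as selectivity falling with [G], which bends the harvest curve downward. G reads 0 % in maple and 0 % in larch at 10.0 min, so I count the new flasks as finished. Yield therefore ranks them inversely to charge at 10 min. Early readings lag with charge too: larch shows 9 % at 1.33 min, maple 24 % at 1.50 min, so I keep that order at 1.0 min.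

North-west's harvest stays below larch's, which caps its yield at 26.9 %. It stays above the straight line from maple to larch, 28.2 mM, which gives a floor of 23.5 %. For south-east, maple's yield is the floor, and the same line run backward gives a cap of 54.2 %. These bounds are readings and carry the scatter of 1.5 percentage points.

The forecast gives south-east > east > north > north-west at 10 min and south-east > east > north > north-west at 1.0 min, with south-east at 49 % and north-west at 25 %, on the view that “That looks like a saturating route to E”. Both numbers lie inside my brackets.

The flask gives south-east > east > north > north-west at 10 min and south-east > east > north > north-west at 1.0 min, with south-east at 50.9 % and north-west at 24.2 %, inside both brackets.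

    G → E, rate k1*[G]/(1 + ([G]/sat1)) (38.0 mM, k = 0.00880 s⁻¹)
    2 G → J (k = 0.170 M⁻¹ s⁻¹)
    L ⇌ E, rate k3*(cs3 - [E]) while solid is left; crystals form when [E] > cs3 (solubility = 0.600 mM, k = 0.420 s⁻¹)

In north-west, G went into J at the start at 19 times the rate at which it went into E, and by 5.00 min G stood at 2.01 % with E at 22.5 %. E meanwhile left solution as crystals of L, half of that turnover being done by 1.44 min, and at 10.0 min L stood at 23.7 % of the G charged, counted within the 24.2 % of E. North-west's harvest of 29.1 mM lies below larch's. The flask like north-west but charged with 0.48 M of G has a floor of 6.73 % from larch's harvest, and it ends at 7.10 %.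

The earlier runs and the new flask were generated by integration on assumed constants; scatter was added.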